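**Strategy.** The target is a 13,14-dihydro-19-hydroxy prostaglandin E (prostanoid numbering): a cyclopentanone ring C8–C12 with the ketone at C9, the (Z)-heptenoic chain on C8, the saturated dihydroxyoctyl chain on C12 and a hydroxyl on C11. Everything rests on cutting C12–C13 and reading C12 as the β-carbon of a C9 enone. In one pot, a lithium dimethyl(alkyl)zincate made from the chain iodide adds to (R)-4-silyloxycyclopent-2-enone anti to the C11 oxygen, and the C8 enolate so formed is alkylated by the (Z)-allylic iodide of the upper chain. One operation thus forms C12–C13 and C7–C8 and sets C12 and C8 from C11. The precursors are bis-silylated (3S,7R)-1-iodooctane-3,7-diol, the enone and methyl (Z)-7-iodohept-5-enoate.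

Key step: step 10

Assumption: (R)-2-[2-(benzyloxy)ethyl]oxirane (3) and (R)-4-[(tert-butyldimethylsilyl)oxy]cyclopent-2-en-1-one (15) are taken as purchasable single enantiomers; positions in the target are given in prostanoid numbering (C1 = carboxyl carbon).

**Lower chain (C13–C20)**

Step 1
Reactants: 1 (R)-but-3-yn-2-ol
Product: 2 (R)-tert-butyl(but-3-yn-2-yloxy)dimethylsilane
Conditions: TBSCl, imidazole, CH2Cl2, 0 °C to rt
Reagents that add atoms: tert-butyldimethylsilyl chloride (TBSCl), CC(C)(C)[Si](C)(C)Cl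
Why: Imidazole-assisted silylation masks the future C19 hydroxyl before the alkyne is metallated, and the stereocentre is not touched.

Step 2
Reactants: 2 (R)-tert-butyl(but-3-yn-2-yloxy)dimethylsilane; 3 (R)-2-[2-(benzyloxy)ethyl]oxirane
Product: 5 (3S,7R)-1-(benzyloxy)-7-[(tert-butyldimethylsilyl)oxy]oct-5-yn-3-ol, via lithium acetylide 4 (not isolated)
Conditions: n-BuLi, THF, −78 °C; BF3·OEt2, then 3, −78 °C; aq. NH4Cl
Reagents that add atoms: none
Why: BF3-promoted opening of a terminal epoxide by a lithium acetylide is an SN2 attack at the unsubstituted carbon, so it should form C16–C17 and leave the epoxide stereocentre (the future C15) unchanged.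

Step 3
Reactants: 5 (3S,7R)-1-(benzyloxy)-7-[(tert-butyldimethylsilyl)oxy]oct-5-yn-3-ol
Product: 6 (3S,7R)-1-(benzyloxy)-3,7-bis[(tert-butyldimethylsilyl)oxy]oct-5-yne
Conditions: TBSCl, imidazole, DMF, rt
Reagents that add atoms: tert-butyldimethylsilyl chloride (TBSCl), CC(C)(C)[Si](C)(C)Cl
Why: Standard silylation of the secondary C15 alcohol gives both carbinols the same protecting group, so that one reagent can remove them at the end.

Step 4
Reactants: 6 (3S,7R)-1-(benzyloxy)-3,7-bis[(tert-butyldimethylsilyl)oxy]oct-5-yne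
Product: 7 (3S,7R)-3,7-bis[(tert-butyldimethylsilyl)oxy]octan-1-ol
Conditions: H2 (1 atm), 10% Pd/C, EtOAc, rt
Reagents that add atoms: none
Why: Heterogeneous hydrogenation should saturate the alkyne and hydrogenolyse the benzyl ether in one operation, while the silyl ethers and both stereocentres are inert in a non-protic solvent.

Step 5
Reactants: 7 (3S,7R)-3,7-bis[(tert-butyldimethylsilyl)oxy]octan-1-ol
Product: 8 (3S,7R)-3,7-bis[(tert-butyldimethylsilyl)oxy]-1-iodooctane
Conditions: PPh3, I2, imidazole, CH2Cl2, 0 °C to rt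
Reagents that add atoms: iodine, II
Why: Appel-type iodination replaces the primary hydroxyl by SN2 displacement of an alkoxyphosphonium ion, and the imidazole buffer keeps the secondary silyl ethers intact.

**Upper chain (C1–C7)**

Step 6
Reactants: 9 hex-5-ynoic acid
Product: 11 7-hydroxyhept-5-ynoic acid, via bromomagnesium alkynide carboxylate 10 (not isolated)
Conditions: EtMgBr (2.2 equiv), THF, 0 to 40 °C; (CH2O)n, 40 °C; aq. HCl
Reagents that add atoms: paraformaldehyde (source of formaldehyde), C=O
Why: Double deprotonation gives an alkynyl Grignard reagent whose carboxylate is protected as its salt, and its addition to formaldehyde should install the C7 hydroxymethyl group.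

Step 7
Reactants: 11 7-hydroxyhept-5-ynoic acid
Product: 12 methyl 7-hydroxyhept-5-ynoate
Conditions: MeOH, cat. H2SO4, rt
Reagents that add atoms: methanol, CO
Why: Fischer esterification in methanol as solvent should esterify the acid cleanly, and the propargylic alcohol is stable to these conditions.

Step 8
Reactants: 12 methyl 7-hydroxyhept-5-ynoate
Product: 13 methyl (5Z)-7-hydroxyhept-5-enoate
Conditions: H2 (1 atm), Lindlar catalyst (Pd on CaCO3 poisoned with Pb(OAc)2), quinoline, EtOAc, rt
Reagents that add atoms: none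
Why: Lindlar semi-hydrogenation delivers both hydrogens to the same face of the alkyne and should stop at the alkene, which sets the C5=C6 Z geometry.

Step 9
Reactants: 13 methyl (5Z)-7-hydroxyhept-5-enoate
Product: 14 methyl (5Z)-7-iodohept-5-enoate
Conditions: PPh3, I2, imidazole, CH2Cl2, 0 °C, dark; used at once
Reagents that add atoms: iodine, II
Why: Appel-type iodination at low temperature is a direct SN2 displacement at the primary allylic carbon and should therefore keep the Z alkene.

**Union and endgame**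

Step 10
Reactants: 8 (3S,7R)-3,7-bis[(tert-butyldimethylsilyl)oxy]-1-iodooctane; 15 (R)-4-[(tert-butyldimethylsilyl)oxy]cyclopent-2-en-1-one; 14 methyl (5Z)-7-iodohept-5-enoate
Product: 19 methyl (5Z)-7-[(1R,2R,3R)-2-[(3S,7R)-3,7-bis[(tert-butyldimethylsilyl)oxy]octyl]-3-[(tert-butyldimethylsilyl)oxy]-5-oxocyclopentyl]hept-5-enoate, via alkyllithium 16 (not isolated), via lithium alkyldimethylzincate 17 (not isolated), via zinc enolate 18 (not isolated)
Conditions: 8, t-BuLi (2.0 equiv), Et2O, −78 °C; Me2Zn (1.0 equiv), −78 to 0 °C; 15, THF, −78 °C; HMPA, 14 (excess), −78 to −40 °C; aq. NH4Cl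
Reagents that add atoms: none
Why: Iodine–lithium exchange on 8 gives the primary alkyllithium 16, which Me2Zn converts into the mixed zincate 17; because methyl is a poor migrating ligand on zinc, 17 should transfer its alkyl group in a 1,4-addition to the β-carbon of enone 15, forming the C12–C13 bond. The closest known reaction type is the three-component prostaglandin coupling (tandem organozincate conjugate addition–enolate alkylation), here with an sp3 alkyl group in place of the usual alkenyl group. No ring is closed. The new C12 stereocentre is controlled by the C11 silyloxy group, which blocks one face so that the alkyl group enters anti to it; the new C8 stereocentre is controlled by C12, since the regiodefined C8–C9 enolate 18 attacks the primary carbon of 14 anti to the fresh C12 chain, which gives the all-trans 8,12,11 pattern. The step needs alkyl transfer over methyl transfer, C-alkylation at C8 faster than proton transfer (which would equilibrate the enolate and expel the C11 silyloxy group), and SN2 instead of SN2' attack with retention of the Z alkene; the low basicity of the zinc enolate, HMPA, excess 14 and the low temperature are meant to secure these.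

Step 11
Reactants: 19 methyl (5Z)-7-[(1R,2R,3R)-2-[(3S,7R)-3,7-bis[(tert-butyldimethylsilyl)oxy]octyl]-3-[(tert-butyldimethylsilyl)oxy]-5-oxocyclopentyl]hept-5-enoate
Product: 20 methyl (5Z)-7-[(1R,2R,3R)-2-[(3S,7R)-3,7-dihydroxyoctyl]-3-hydroxy-5-oxocyclopentyl]hept-5-enoate
Conditions: HF·pyridine, MeCN, 0 °C to rt
Reagents that add atoms: none
Why: Fluoride-driven Si–O cleavage in a pyridine-buffered medium should remove all three silyl groups without the strong acid or base that would dehydrate the C11 β-hydroxy ketone, and no stereocentre is involved.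

Step 12
Reactants: 20 methyl (5Z)-7-[(1R,2R,3R)-2-[(3S,7R)-3,7-dihydroxyoctyl]-3-hydroxy-5-oxocyclopentyl]hept-5-enoate
Product: 21 (5Z)-7-[(1R,2R,3R)-2-[(3S,7R)-3,7-dihydroxyoctyl]-3-hydroxy-5-oxocyclopentyl]hept-5-enoic acid (CNP0414125.1)
Conditions: porcine liver esterase, phosphate buffer pH 7.5–8, acetone co-solvent, 30 °C
Reagents that add atoms: water, O
Why: Enzymatic ester hydrolysis near neutral pH should free the acid without the hydroxide that would eliminate the C11 hydroxyl or epimerise C8.

**Compound list**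

1 | (R)-but-3-yn-2-ol | C[C@@H](O)C#C | starting material
2 | (R)-tert-butyl(but-3-yn-2-yloxy)dimethylsilane | C[C@@H](O[Si](C)(C)C(C)(C)C)C#C | intermediate
3 | (R)-2-[2-(benzyloxy)ethyl]oxirane | C1[C@H](O1)CCOCc2ccccc2 | starting material
4 | lithium acetylide of 2, lithium (R)-3-[(tert-butyldimethylsilyl)oxy]but-1-yn-1-ide | C[C@@H](O[Si](C)(C)C(C)(C)C)C#C[Li] | intermediate (not isolated)
5 | (3S,7R)-1-(benzyloxy)-7-[(tert-butyldimethylsilyl)oxy]oct-5-yn-3-ol | C[C@@H](O[Si](C)(C)C(C)(C)C)C#CC[C@H](O)CCOCc1ccccc1 | intermediate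
6 | (3S,7R)-1-(benzyloxy)-3,7-bis[(tert-butyldimethylsilyl)oxy]oct-5-yne | C[C@@H](O[Si](C)(C)C(C)(C)C)C#CC[C@H](O[Si](C)(C)C(C)(C)C)CCOCc1ccccc1 | intermediate
7 | (3S,7R)-3,7-bis[(tert-butyldimethylsilyl)oxy]octan-1-ol | C[C@@H](O[Si](C)(C)C(C)(C)C)CCC[C@H](O[Si](C)(C)C(C)(C)C)CCO | intermediate
8 | (3S,7R)-3,7-bis[(tert-butyldimethylsilyl)oxy]-1-iodooctane | C[C@@H](O[Si](C)(C)C(C)(C)C)CCC[C@H](O[Si](C)(C)C(C)(C)C)CCI | intermediate
9 | hex-5-ynoic acid | C#CCCCC(=O)O | starting material
10 | bromomagnesium 6-(bromomagnesio)hex-5-ynoate | Br[Mg]C#CCCCC(=O)O[Mg]Br | intermediate (not isolated)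
11 | 7-hydroxyhept-5-ynoic acid | OCC#CCCCC(=O)O | intermediate
12 | methyl 7-hydroxyhept-5-ynoate | OCC#CCCCC(=O)OC | intermediate
13 | methyl (5Z)-7-hydroxyhept-5-enoate | OC/C=C\CCCC(=O)OC | intermediate
14 | methyl (5Z)-7-iodohept-5-enoate | IC/C=C\CCCC(=O)OC | intermediate
15 | (R)-4-[(tert-butyldimethylsilyl)oxy]cyclopent-2-en-1-one | O=C1C=C[C@H](O[Si](C)(C)C(C)(C)C)C1 | starting material
16 | 3,7-bis[(tert-butyldimethylsilyl)oxy]octyllithium with the spatial arrangement of 8 (formally 3R,7R, because lithium ranks below carbon) | C[C@@H](O[Si](C)(C)C(C)(C)C)CCC[C@H](O[Si](C)(C)C(C)(C)C)CC[Li] | intermediate (not isolated)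
17 | lithium [(3S,7R)-3,7-bis[(tert-butyldimethylsilyl)oxy]octyl]dimethylzincate | C[C@@H](O[Si](C)(C)C(C)(C)C)CCC[C@H](O[Si](C)(C)C(C)(C)C)CC[Zn-](C)C.[Li+] | intermediate (not isolated)
18 | lithium dimethylzincate C8=C9 enolate of the 11,12-trans conjugate adduct (C11 R, C12 R, chain centres as in 8) | C[C@@H](O[Si](C)(C)C(C)(C)C)CCC[C@H](O[Si](C)(C)C(C)(C)C)CC[C@H]1[C@H](O[Si](C)(C)C(C)(C)C)CC(O[Zn-](C)C)=C1.[Li+] | intermediate (not isolated)
19 | methyl (5Z)-7-[(1R,2R,3R)-2-[(3S,7R)-3,7-bis[(tert-butyldimethylsilyl)oxy]octyl]-3-[(tert-butyldimethylsilyl)oxy]-5-oxocyclopentyl]hept-5-enoate | C[C@@H](O[Si](C)(C)C(C)(C)C)CCC[C@H](O[Si](C)(C)C(C)(C)C)CC[C@H]1[C@H](O[Si](C)(C)C(C)(C)C)CC(=O)[C@@H]1C/C=C\CCCC(=O)OC | intermediate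
20 | methyl (5Z)-7-[(1R,2R,3R)-2-[(3S,7R)-3,7-dihydroxyoctyl]-3-hydroxy-5-oxocyclopentyl]hept-5-enoate | C[C@@H](O)CCC[C@H](O)CC[C@H]1[C@H](O)CC(=O)[C@@H]1C/C=C\CCCC(=O)OC | intermediate
21 | (5Z)-7-[(1R,2R,3R)-2-[(3S,7R)-3,7-dihydroxyoctyl]-3-hydroxy-5-oxocyclopentyl]hept-5-enoic acid | C[C@@H](O)CCC[C@H](O)CC[C@H]1[C@H](O)CC(=O)[C@@H]1C/C=C\CCCC(=O)O | target

**Step count.** Total: 12 steps. Longest linear sequence: 8 steps (steps 1–5, then 10, 11 and 12).

**Steps most likely to fail**

Step 10. C-alkylation of the zinc enolate by the Z-allylic iodide may be slower than proton transfer between enolate and product; the enolate would then equilibrate and eject the C11 silyloxy group, and partial SN2' attack would erode the alkene geometry. The fallback sets out from 12 and comes back at 19. Appel-type iodination of 12 (PPh3, I2, imidazole, CH2Cl2, 0 °C) should give methyl 7-iodohept-5-ynoate F1, a faster and less hindered propargylic electrophile. The same one-pot sequence from 8 and 15 (through 16, 17 and 18), trapped with F1, should give methyl 7-[(1R,2R,3R)-2-[(3S,7R)-3,7-bis[(tert-butyldimethylsilyl)oxy]octyl]-3-[(tert-butyldimethylsilyl)oxy]-5-oxocyclopentyl]hept-5-ynoate F2. Semi-hydrogenation of F2 (H2, Lindlar catalyst (Pd on CaCO3 poisoned with Pb(OAc)2), quinoline, EtOAc) then sets the Z alkene after the coupling and gives 19.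

Step 4. During alkyne saturation the propargylic (then allylic) C19–O bond may be hydrogenolysed, or debenzylation may stall in the non-protic solvent that the silyl ethers require. The fallback sets out from 6 and comes back at 7. Metal-free diimide reduction (p-toluenesulfonyl hydrazide, NaOAc, DME–H2O, reflux) should saturate the alkyne without touching any C–O bond and give (3S,7R)-1-(benzyloxy)-3,7-bis[(tert-butyldimethylsilyl)oxy]octane F3. The benzyl group of F3 is then removed separately (H2, Pd(OH)2/C, EtOAc) to give 7.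

Step 12. Enzymatic turnover may be slow for this polar triol ester, and a long incubation at pH 8 risks dehydration of the C11 β-hydroxy ketone to the cyclopentenone. The fallback sets out from 19 and comes back at 21. The methyl ester is cleaved chemically while all three hydroxyls are still silylated, with trimethyltin hydroxide (Me3SnOH) in 1,2-dichloroethane at 60–70 °C, to give (5Z)-7-[(1R,2R,3R)-2-[(3S,7R)-3,7-bis[(tert-butyldimethylsilyl)oxy]octyl]-3-[(tert-butyldimethylsilyl)oxy]-5-oxocyclopentyl]hept-5-enoic acid F4. Desilylation of F4 with HF·pyridine in MeCN then gives 21 directly, so that the free β-hydroxy ketone never meets hydrolytic conditions.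

**Further compounds**

F1 | step 10 | methyl 7-iodohept-5-ynoate | ICC#CCCCC(=O)OC
F2 | step 10 | methyl 7-[(1R,2R,3R)-2-[(3S,7R)-3,7-bis[(tert-butyldimethylsilyl)oxy]octyl]-3-[(tert-butyldimethylsilyl)oxy]-5-oxocyclopentyl]hept-5-ynoate | C[C@@H](O[Si](C)(C)C(C)(C)C)CCC[C@H](O[Si](C)(C)C(C)(C)C)CC[C@H]1[C@H](O[Si](C)(C)C(C)(C)C)CC(=O)[C@@H]1CC#CCCCC(=O)OC
F3 | step 4 | (3S,7R)-1-(benzyloxy)-3,7-bis[(tert-butyldimethylsilyl)oxy]octane | C[C@@H](O[Si](C)(C)C(C)(C)C)CCC[C@H](O[Si](C)(C)C(C)(C)C)CCOCc1ccccc1
F4 | step 12 | (5Z)-7-[(1R,2R,3R)-2-[(3S,7R)-3,7-bis[(tert-butyldimethylsilyl)oxy]octyl]-3-[(tert-butyldimethylsilyl)oxy]-5-oxocyclopentyl]hept-5-enoic acid | C[C@@H](O[Si](C)(C)C(C)(C)C)CCC[C@H](O[Si](C)(C)C(C)(C)C)CC[C@H]1[C@H](O[Si](C)(C)C(C)(C)C)CC(=O)[C@@H]1C/C=C\CCCC(=O)O
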